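**Assumptions (one line):** germacrane numbering is used (C1 ketone, C3/C10 furanone carbons, C6/C7 lactone junction, C8 angelate; target = 6R,7R,8S,10R, 4Z); a one-flask, two-stage operation with no intermediate purification is counted as one step.

## Retrosynthetic overview

1. Lychnopholide (1) ⇒ cut C6–C7 and the lactone C–O: intramolecular Cr(II) allylation of the Z-enal/allylic bromide 2 closes the 10-membered carbocycle, and the C6 oxygen then lactonises onto C12.
2. 2 ⇒ furanone alcohol 3 plus activated angelate 4 (C8 ester), followed by unmasking of the enal and SN2′ bromination.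
3. 3 ⇒ C1–C2 bond: the lithium acetylide of Z-enyne acetal 5 opens hydroxy-γ-lactone 6; Au-catalysed 5-endo closure of the α′-hydroxy ynone gives the 3(2H)-furanone.
4. 5 comes from but-2-yn-1-ol (7) and ethynyltrimethylsilane (8); 6 from chiral-pool lactone 9 (C8; C10 by enolate hydroxylation) and tert-butyl acrylate (10); 4 from angelic acid (11).
5. Ring order: furanone (step 14) → 10-membered carbocycle (step 18, key macrocyclisation) → α-methylene-γ-lactone (same step).

## Route

### Fragment A: Z-enyne acetal 5 (C2–C6, C15)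

**Step 1**
Reactants: 7 but-2-yn-1-ol
Product: 12 (2Z)-3-iodobut-2-en-1-ol
Conditions: Red-Al, Et2O, 0 °C→rt; EtOAc quench; I2, THF, −78→0 °C
Reagents that add atoms: iodine, II
Why: alkoxide-directed trans-hydroalumination puts Al on C3 in a five-membered alanate, and iodinolysis with retention gives the Z-vinyl iodide that fixes the C4=C5 geometry.

**Step 2**
Reactants: 12; 8 ethynyltrimethylsilane
Product: 13 (2Z)-3-methyl-5-(trimethylsilyl)pent-2-en-4-yn-1-ol
Conditions: PdCl2(PPh3)2 (2 mol%), CuI (4 mol%), i-Pr2NH, THF, rt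
Reagents that add atoms: none (8 is a reactant)
Why: Sonogashira coupling of a vinyl iodide proceeds with retention of alkene geometry and tolerates the free alcohol.

**Step 3**
Reactants: 13
Product: 14 (2Z)-3-methyl-5-(trimethylsilyl)pent-2-en-4-ynal
Conditions: activated MnO2, CH2Cl2, rt, dark
Reagents that add atoms: none
Why: neutral MnO2 oxidation of the allylic alcohol gives the enal without Z/E erosion.

**Step 4**
Reactants: 14
Product: 15 2-[(1Z)-2-methyl-4-(trimethylsilyl)but-1-en-3-yn-1-yl]-1,3-dioxolane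
Conditions: TMSOCH2CH2OTMS, TMSOTf (5 mol%), CH2Cl2, −78→−20 °C; pyridine quench
Reagents that add atoms: 1,2-bis(trimethylsilyloxy)ethane, C[Si](C)(C)OCCO[Si](C)(C)C
Why: Noyori acetalisation is aprotic and low-temperature, so the Z-enal is masked without isomerisation or conjugate addition.

**Step 5**
Reactants: 15
Product: 5 2-[(1Z)-2-methylbut-1-en-3-yn-1-yl]-1,3-dioxolane
Conditions: K2CO3, MeOH, 0 °C→rt
Reagents that add atoms: none
Why: methanolysis of the alkynyl C–Si bond frees the terminal alkyne; the acetal is base-stable.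

### Fragment B: hydroxy-lactone 6 (C1, C7–C14)

**Step 6**
Reactants: 9 (5S)-5-(hydroxymethyl)oxolan-2-one
Product: 16 (5S)-5-[(triethylsilyloxy)methyl]oxolan-2-one
Conditions: TESCl, imidazole, DMAP (cat.), CH2Cl2, 0 °C
Reagents that add atoms: chlorotriethylsilane, CC[Si](Cl)(CC)CC
Why: silylation of the primary alcohol; the lactone stereocentre (future C8, S) comes from the chiral pool.

**Step 7**
Reactants: 16
Product: 17 (3R,5S)-3-methyl-5-[(triethylsilyloxy)methyl]oxolan-2-one (trans major; configuration at C3 is irrelevant)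
Conditions: LDA, THF, −78 °C; MeI
Reagents that add atoms: iodomethane, CI
Why: lactone enolate alkylation installs the C14 methyl; the new centre is re-enolised in step 8.

**Step 8**
Reactants: 17
Product: 18 (3R,5S)-3-hydroxy-3-methyl-5-[(triethylsilyloxy)methyl]oxolan-2-one
Conditions: KHMDS, THF, −78 °C; 3-phenyl-2-(phenylsulfonyl)oxaziridine, −78 °C
Reagents that add atoms: Davis oxaziridine, O=S(=O)(N1OC1c1ccccc1)c1ccccc1
Why: Davis enolate hydroxylation occurs on the face anti to the C5 CH2OSiEt3 group, giving OH trans to it, which is the 10R configuration (8,10-syn).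

**Step 9**
Reactants: 18
Product: 19 (2S,4R)-4-hydroxy-4-methyl-5-oxooxolane-2-carbaldehyde
Conditions: (COCl)2 (4 equiv), DMSO (8 equiv), CH2Cl2, −78→−40 °C; i-Pr2NEt, −78→0 °C; used crude
Reagents that add atoms: none
Why: under Swern conditions a primary TES ether is cleaved and oxidised directly to the aldehyde; the tertiary alcohol cannot be oxidised, and the hindered base at low temperature limits C8 epimerisation.

**Step 10**
Reactants: 19; 10 tert-butyl acrylate
Product: 20 tert-butyl 2-{hydroxy[(2S,4R)-4-hydroxy-4-methyl-5-oxooxolan-2-yl]methyl}prop-2-enoate (both carbinol epimers)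
Conditions: DABCO (1 equiv), 10 (5 equiv), THF/MeOH 9:1, rt, 24–48 h
Reagents that add atoms: none (10 is a reactant)
Why: Morita–Baylis–Hillman reaction forms C7–C11 on the electrophilic α-oxy aldehyde; the new C7 carbinol centre is erased in step 17, so its configuration does not matter.

**Step 11**
Reactants: 20
Product: 6 tert-butyl 2-{[(tert-butyldimethylsilyl)oxy][(2S,4R)-4-hydroxy-4-methyl-5-oxooxolan-2-yl]methyl}prop-2-enoate
Conditions: TBSCl, imidazole, DMF, rt→40 °C
Reagents that add atoms: tert-butyldimethylsilyl chloride, CC(C)(C)[Si](C)(C)Cl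
Why: TBSCl/imidazole silylates the secondary allylic alcohol selectively and leaves the hindered tertiary alcohol free for furanone formation.

### Angelate donor

**Step 12**
Reactants: 11 angelic acid
Product: 4 (2Z)-2-methylbut-2-enoic 2,4,6-trichlorobenzoic anhydride (used as filtered toluene solution)
Conditions: 2,4,6-trichlorobenzoyl chloride, Et3N, toluene, rt, 2 h
Reagents that add atoms: 2,4,6-trichlorobenzoyl chloride, O=C(Cl)c1c(Cl)cc(Cl)cc1Cl
Why: Yamaguchi mixed-anhydride formation activates the acid without DMAP, which avoids angelate→tiglate isomerisation.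

### Fragment union and endgame

**Step 13**
Reactants: 5; 6
Product: 21 tert-butyl (4S,6R,10Z)-3-[(tert-butyldimethylsilyl)oxy]-11-(1,3-dioxolan-2-yl)-4,6-dihydroxy-6,10-dimethyl-2-methylidene-7-oxoundec-10-en-8-ynoate (C3 epimers; in equilibrium with its lactol)
Conditions: 5 (2.3 equiv), n-BuLi (2.2 equiv), THF, −78 °C; add 6, −78→−30 °C; AcOH quench at −78 °C (excess 5 recovered)
Reagents that add atoms: none
Why: alkynylation of the γ-lactone forms C1–C2. The first equivalent of acetylide deprotonates the tertiary OH, and the tetrahedral lithium hemiketal prevents over-addition. The tert-butyl ester and TBS ether are inert at this temperature, and the lactone has no α-hydrogen, so C8 and C10 are untouched.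

**Step 14**
Reactants: 21
Product: 3 tert-butyl (4S)-3-[(tert-butyldimethylsilyl)oxy]-5-{(2R)-5-[(1Z)-1-(1,3-dioxolan-2-yl)prop-1-en-2-yl]-2-methyl-3-oxo-2,3-dihydrofuran-2-yl}-4-hydroxy-2-methylidenepentanoate (C3 epimers)
Conditions: Ph3PAuNTf2 (3 mol%), toluene, rt
Reagents that add atoms: none
Why: Au(I)-catalysed 5-endo-dig cycloisomerisation of the α′-hydroxy ynone gives the 3(2H)-furanone; the C10–O bond is not broken, so 10R is retained, and the C8–OH would only give a 7-membered ring.

**Step 15**
Reactants: 3; 4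
Product: 22 tert-butyl (4S)-3-[(tert-butyldimethylsilyl)oxy]-5-{(2R)-5-[(1Z)-1-(1,3-dioxolan-2-yl)prop-1-en-2-yl]-2-methyl-3-oxo-2,3-dihydrofuran-2-yl}-2-methylidene-4-{[(2Z)-2-methylbut-2-enoyl]oxy}pentanoate
Conditions: 4 (3 equiv), Et3N, toluene, 80 °C (no DMAP)
Reagents that add atoms: none (4 is a reactant)
Why: Yamaguchi-type esterification; the alcohol attacks the unhindered angeloyl carbonyl of the mixed anhydride with retention at C8 and without Z→E isomerisation, and the tert-butyl ester cannot lactonise onto C8–OH.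

**Step 16**
Reactants: 22
Product: 23 tert-butyl (4S)-3-hydroxy-2-methylidene-4-{[(2Z)-2-methylbut-2-enoyl]oxy}-5-{(2R)-2-methyl-3-oxo-5-[(2Z)-4-oxobut-2-en-2-yl]-2,3-dihydrofuran-2-yl}pentanoate (C3 epimers)
Conditions: 48% aq. HF, MeCN, 0 °C→rt
Reagents that add atoms: water, O
Why: aqueous HF removes the secondary TBS ether and hydrolyses the dioxolane in one operation, revealing the C6 Z-enal and the allylic alcohol; the tert-butyl ester, angelate and furanone are stable.

**Step 17**
Reactants: 23
Product: 2 tert-butyl (2Z,4S)-2-(bromomethyl)-4-{[(2Z)-2-methylbut-2-enoyl]oxy}-5-{(2R)-2-methyl-3-oxo-5-[(2Z)-4-oxobut-2-en-2-yl]-2,3-dihydrofuran-2-yl}pent-2-enoate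
Conditions: NBS, Me2S (pre-mixed, Me2S in slight excess), CH2Cl2, −20→0 °C
Reagents that add atoms: N-bromosuccinimide, O=C1CCC(=O)N1Br
Why: Corey–Kim-type bromination of a Baylis–Hillman alcohol proceeds with SN2′ allylic transposition to the (Z)-2-(bromomethyl)enoate, so both carbinol epimers converge and the aldehyde is tolerated.

**Step 18**
Reactants: 2
Product: 1 lychnopholide
Conditions: CrCl2 (10 equiv), THF, rt, syringe-pump addition to about 2 mM; then TFA, CH2Cl2, 0 °C (same flask after solvent exchange)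
Reagents that add atoms: none
Why: intramolecular Nozaki–Hiyama (Barbier-type) allylation closes the 10-membered ring by γ-attack of the allylchromium (C7) on the C6 aldehyde, creating the exocyclic C11=C13 alkene. A chair transition state with both tether termini (C5, C8) pseudo-equatorial gives the 6,7-anti adduct, and the C8 acyloxy stereocentre should select the 6R,7R face. Acid then closes the trans α-methylene-γ-lactone from the C6 alcohol and the tert-butyl ester.

## Compound list

1 | lychnopholide, (6R,7R,8S,10R,4Z)-furanoheliangolide 8-angelate | C=C1C(=O)O[C@@H]2/C=C(/C)C3=CC(=O)[C@@](C)(C[C@H](OC(=O)/C(C)=C\C)[C@@H]12)O3 | target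
2 | tert-butyl (2Z,4S)-2-(bromomethyl)-4-{[(2Z)-2-methylbut-2-enoyl]oxy}-5-{(2R)-2-methyl-3-oxo-5-[(2Z)-4-oxobut-2-en-2-yl]-2,3-dihydrofuran-2-yl}pent-2-enoate | BrC/C(C(=O)OC(C)(C)C)=C\[C@@H](OC(=O)/C(C)=C\C)C[C@@]1(C)OC(/C(C)=C\C=O)=CC1=O | intermediate
3 | tert-butyl (4S)-3-[(tert-butyldimethylsilyl)oxy]-5-{(2R)-5-[(1Z)-1-(1,3-dioxolan-2-yl)prop-1-en-2-yl]-2-methyl-3-oxo-2,3-dihydrofuran-2-yl}-4-hydroxy-2-methylidenepentanoate (C3 epimers) | C=C(C(=O)OC(C)(C)C)C(O[Si](C)(C)C(C)(C)C)[C@@H](O)C[C@@]1(C)OC(/C(C)=C\C2OCCO2)=CC1=O | intermediate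
4 | (2Z)-2-methylbut-2-enoic 2,4,6-trichlorobenzoic anhydride | C/C=C(/C)C(=O)OC(=O)c1c(Cl)cc(Cl)cc1Cl | intermediate
5 | 2-[(1Z)-2-methylbut-1-en-3-yn-1-yl]-1,3-dioxolane | C#C/C(C)=C\C1OCCO1 | intermediate
6 | tert-butyl 2-{[(tert-butyldimethylsilyl)oxy][(2S,4R)-4-hydroxy-4-methyl-5-oxooxolan-2-yl]methyl}prop-2-enoate (epimers at the silyloxy carbon) | C=C(C(=O)OC(C)(C)C)C(O[Si](C)(C)C(C)(C)C)[C@@H]1C[C@@](C)(O)C(=O)O1 | intermediate
7 | but-2-yn-1-ol | CC#CCO | starting material
8 | ethynyltrimethylsilane | C#C[Si](C)(C)C | starting material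
9 | (5S)-5-(hydroxymethyl)oxolan-2-one | OC[C@@H]1CCC(=O)O1 | starting material
10 | tert-butyl acrylate | C=CC(=O)OC(C)(C)C | starting material
11 | angelic acid, (2Z)-2-methylbut-2-enoic acid | C/C=C(/C)C(=O)O | starting material
12 | (2Z)-3-iodobut-2-en-1-ol | C/C(I)=C/CO | intermediate
13 | (2Z)-3-methyl-5-(trimethylsilyl)pent-2-en-4-yn-1-ol | C[Si](C)(C)C#C/C(C)=C\CO | intermediate
14 | (2Z)-3-methyl-5-(trimethylsilyl)pent-2-en-4-ynal | C[Si](C)(C)C#C/C(C)=C\C=O | intermediate
15 | 2-[(1Z)-2-methyl-4-(trimethylsilyl)but-1-en-3-yn-1-yl]-1,3-dioxolane | C[Si](C)(C)C#C/C(C)=C\C1OCCO1 | intermediate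
16 | (5S)-5-[(triethylsilyloxy)methyl]oxolan-2-one | CC[Si](CC)(CC)OC[C@@H]1CCC(=O)O1 | intermediate
17 | (3R,5S)-3-methyl-5-[(triethylsilyloxy)methyl]oxolan-2-one | CC[Si](CC)(CC)OC[C@@H]1C[C@@H](C)C(=O)O1 | intermediate
18 | (3R,5S)-3-hydroxy-3-methyl-5-[(triethylsilyloxy)methyl]oxolan-2-one | CC[Si](CC)(CC)OC[C@@H]1C[C@@](C)(O)C(=O)O1 | intermediate
19 | (2S,4R)-4-hydroxy-4-methyl-5-oxooxolane-2-carbaldehyde | O=C[C@@H]1C[C@@](C)(O)C(=O)O1 | intermediate
20 | tert-butyl 2-{hydroxy[(2S,4R)-4-hydroxy-4-methyl-5-oxooxolan-2-yl]methyl}prop-2-enoate (carbinol epimers) | C=C(C(=O)OC(C)(C)C)C(O)[C@@H]1C[C@@](C)(O)C(=O)O1 | intermediate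
21 | tert-butyl (4S,6R,10Z)-3-[(tert-butyldimethylsilyl)oxy]-11-(1,3-dioxolan-2-yl)-4,6-dihydroxy-6,10-dimethyl-2-methylidene-7-oxoundec-10-en-8-ynoate (C3 epimers) | C=C(C(=O)OC(C)(C)C)C(O[Si](C)(C)C(C)(C)C)[C@@H](O)C[C@@](C)(O)C(=O)C#C/C(C)=C\C1OCCO1 | intermediate
22 | tert-butyl (4S)-3-[(tert-butyldimethylsilyl)oxy]-5-{(2R)-5-[(1Z)-1-(1,3-dioxolan-2-yl)prop-1-en-2-yl]-2-methyl-3-oxo-2,3-dihydrofuran-2-yl}-2-methylidene-4-{[(2Z)-2-methylbut-2-enoyl]oxy}pentanoate (C3 epimers) | C=C(C(=O)OC(C)(C)C)C(O[Si](C)(C)C(C)(C)C)[C@@H](OC(=O)/C(C)=C\C)C[C@@]1(C)OC(/C(C)=C\C2OCCO2)=CC1=O | intermediate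
23 | tert-butyl (4S)-3-hydroxy-2-methylidene-4-{[(2Z)-2-methylbut-2-enoyl]oxy}-5-{(2R)-2-methyl-3-oxo-5-[(2Z)-4-oxobut-2-en-2-yl]-2,3-dihydrofuran-2-yl}pentanoate (C3 epimers) | C=C(C(=O)OC(C)(C)C)C(O)[C@@H](OC(=O)/C(C)=C\C)C[C@@]1(C)OC(/C(C)=C\C=O)=CC1=O | intermediate

## Summary

**Total step count:** 18 (fragment A: 5; fragment B: 6; angelate donor: 1; union and endgame: 6).

**Longest linear sequence:** 12 steps (steps 6–11, then 13–18, from lactone 9), which is 12/18 = two thirds of the total.

**Three steps most likely to fail, with fallbacks**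

1. **Step 18 (Cr-mediated macrocyclisation/lactonisation).** Risks are the wrong C6/C7 diastereomer (cis-lactone), oligomerisation, and Z→E erosion of the enal. Fallback: change the ring-closing bond. Run the allylation intermolecularly between enynal 14 and the allylic bromide derived from 20 to set C6/C7 and the lactone first. Then close the 10-membered ring at C1–C2 by intramolecular Nozaki–Hiyama–Kishi alkynylation (iodoalkyne onto a C1 aldehyde), oxidise to the ynone and form the furanone transannularly with Au(I).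

2. **Step 13 (acetylide opening of the hindered α-alkoxido lactone next to an acrylate).** Risks are sluggish addition, attack on the acrylate, or ynone/lactol complications. Fallback: change the fragment-joining bond to C3–C4. Add lithium TMS-acetylide to lactone 18 before the Baylis–Hillman sequence and carry C1 as a protected propargylic alcohol. Later join the fragments by Sonogashira coupling with the dioxolane of (Z)-3-iodobut-2-enal (from 12), then oxidise to the ynone.

3. **Step 10 (Baylis–Hillman on the α-acyloxy aldehyde 19 with a slow acrylate).** Risks are C8 epimerisation and lactone degradation over long exposure to the amine. Fallback: replace the amine-catalysed reaction with a stoichiometric vinylmetal addition. Generate [α-(tert-butoxycarbonyl)vinyl]diisobutylalane from tert-butyl propiolate (DIBAL-H/NMO) and add it to 19 at −78 °C, which gives the same adduct 20 under non-basic conditions.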